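**Assumptions**
- Bromination of 1 goes para to the free phenol (at C6). Boronic acid 6 is treated as commercially available.
- The SMILES gives (1S,2R), trans, for the dihydronaphthalene. I label the diarylmethine carbon C1 (= C7') and the CH–CH2OH carbon C2 (= C8').

**Retrosynthesis**
1. Vitedoin A comes from diol 12 by chemoselective MnO2 oxidation of the allylic alcohol, followed by removal of both benzyl groups. Diol 12 comes from DIBAL reduction of diester 11.
2. The dihydronaphthalene ring is the only ring formed in the route. It closes last, by intramolecular aldol condensation of an aryl aldehyde onto a tert-butyl ester enolate. C2 is equilibrated to the trans isomer there.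
3. The aryl aldehyde comes from an aryl bromide by Pd-catalysed formylation. The bromide carries a succinate side chain made by alkylating a 3,3-diarylpropanoate.
4. C1 is set by Rh-catalysed asymmetric 1,4-arylation of a cinnamate. The cinnamate comes from Wittig olefination of a bromo-aldehyde made from commercial 3-hydroxy-2-methoxybenzaldehyde. Aromatic ring A is present from the start.

---

**Step 1**
Reactants: 1 (3-hydroxy-2-methoxybenzaldehyde)
Product: 2 (6-bromo-3-hydroxy-2-methoxybenzaldehyde)
Conditions: NBS, MeCN, 0 °C → rt
Reagents that add atoms: N-bromosuccinimide, O=C1CCC(=O)N1Br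
Why: Electrophilic aromatic bromination goes para to the free phenol, which marks the carbon that will become C4a and later C4. No stereocentre is involved.

**Step 2**
Reactants: 2
Product: 3 (3-(benzyloxy)-6-bromo-2-methoxybenzaldehyde)
Conditions: BnBr, K2CO3, DMF, rt
Reagents that add atoms: benzyl bromide, BrCc1ccccc1
Why: Williamson etherification masks the phenol as a benzyl ether. This protects it from the strong bases in steps 5 and 7.

**Step 3**
Reactants: 3; 4 (methyl 2-(triphenylphosphoranylidene)acetate)
Product: 5 (methyl (E)-3-[3-(benzyloxy)-6-bromo-2-methoxyphenyl]acrylate)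
Conditions: toluene, 110 °C
Reagents that add atoms: none
Why: Wittig olefination with a stabilised ylide gives the E-enoate, the acceptor for the asymmetric arylation.

**Step 4**
Reactants: 5; 6 ([4-(benzyloxy)-3-methoxyphenyl]boronic acid)
Product: 7 (methyl (S)-3-[3-(benzyloxy)-6-bromo-2-methoxyphenyl]-3-[4-(benzyloxy)-3-methoxyphenyl]propanoate)
Conditions: [RhCl(C2H4)2]2 (2 mol%), (R)-BINAP, aq. KOH (cat.), dioxane/H2O 10:1, 100 °C
Reagents that add atoms: none
Why: Hayashi–Miyaura Rh-catalysed asymmetric conjugate addition of the aryl group to the β-carbon. The chiral ligand and the large steric difference between the two aryl groups set the benzhydryl stereocentre (C1 = S). The ligand enantiomer is chosen to give S. The Rh-enolate is protonated, so no second stereocentre forms.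

**Step 5**
Reactants: 7; 8 (tert-butyl bromoacetate)
Product: 9 (4-tert-butyl 1-methyl 2-{(S)-[3-(benzyloxy)-6-bromo-2-methoxyphenyl][4-(benzyloxy)-3-methoxyphenyl]methyl}succinate, mixture of C2 epimers)
Conditions: LDA, THF, −78 °C; then 8
Reagents that add atoms: none beyond reactant 8
Why: Ester-enolate alkylation installs C8–C9 on C8'. C8' is formed with substrate-controlled diastereoselectivity, but its configuration does not matter because it is equilibrated in step 7. C1 is untouched.

**Step 6**
Reactants: 9
Product: 10 (the 6-formyl analogue of 9)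
Conditions: Pd(OAc)2, nBuPAd2, TMEDA, CO/H2 (1:1, 20 bar), toluene, 100 °C
Reagents that add atoms: carbon monoxide, [C-]#[O+]
Why: Pd-catalysed reductive carbonylation (formylation) of the aryl bromide installs the C7 aldehyde at the carbon that becomes C4a-bound. The esters and benzyl ethers survive.

**Step 7**
Reactants: 10
Product: 11 (3-tert-butyl 2-methyl (1S,2R)-7-(benzyloxy)-1-[4-(benzyloxy)-3-methoxyphenyl]-8-methoxy-1,2-dihydronaphthalene-2,3-dicarboxylate)
Conditions: KOtBu, THF/tBuOH 4:1, 0 → 40 °C
Reagents that add atoms: none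
Why: Intramolecular aldol condensation (Stobbe/Knoevenagel type): the tert-butyl ester enolate adds to the aryl aldehyde to form the six-membered ring, then E1cB dehydration gives the conjugated C7=C8 enoate. The base also epimerises the ester-bearing C2 (= C8'). It settles on the trans isomer, with C1 aryl and C2 CO2Me pseudo-diaxial, which is favoured by peri-strain from 8-OMe and allylic strain from the C3 ester. C1 is not acidic and is retained.

**Step 8**
Reactants: 11
Product: 12 ([(1S,2R)-7-(benzyloxy)-1-[4-(benzyloxy)-3-methoxyphenyl]-8-methoxy-1,2-dihydronaphthalene-2,3-diyl]dimethanol)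
Conditions: DIBAL-H (6 equiv), CH2Cl2, −78 → 0 °C
Reagents that add atoms: none
Why: DIBAL reduces both the saturated methyl ester and the conjugated tert-butyl ester (1,2-reduction) to primary alcohols. Benzyl ethers and both stereocentres are untouched.

**Step 9**
Reactants: 12
Product: 13 ((1S,2R)-7-(benzyloxy)-1-[4-(benzyloxy)-3-methoxyphenyl]-2-(hydroxymethyl)-8-methoxy-1,2-dihydronaphthalene-3-carbaldehyde)
Conditions: MnO2 (20 equiv), CH2Cl2, rt
Reagents that add atoms: none
Why: MnO2 oxidises only the allylic (cinnamyl-type) C9 alcohol. The C9' alcohol is non-allylic and survives, and neither stereocentre can epimerise under these conditions.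

**Step 10**
Reactants: 13
Product: 14 (vitedoin A)
Conditions: BCl3, pentamethylbenzene, CH2Cl2, −78 °C
Reagents that add atoms: none
Why: BCl3 with a cation scavenger cleaves both aryl benzyl ethers without hydrogenation, so the conjugated alkene and aldehyde are preserved. This gives the free 7-OH and 4'-OH.

---

**Compound list**

| # | Name | SMILES | Role |
|---|---|---|---|
| 1 | 3-hydroxy-2-methoxybenzaldehyde | COc1c(O)cccc1C=O | starting material |
| 2 | 6-bromo-3-hydroxy-2-methoxybenzaldehyde | COc1c(O)ccc(Br)c1C=O | intermediate |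
| 3 | 3-(benzyloxy)-6-bromo-2-methoxybenzaldehyde | COc1c(OCc2ccccc2)ccc(Br)c1C=O | intermediate |
| 4 | methyl (triphenylphosphoranylidene)acetate | COC(=O)C=P(c1ccccc1)(c1ccccc1)c1ccccc1 | starting material |
| 5 | methyl (E)-3-[3-(benzyloxy)-6-bromo-2-methoxyphenyl]acrylate | COc1c(OCc2ccccc2)ccc(Br)c1/C=C/C(=O)OC | intermediate |
| 6 | [4-(benzyloxy)-3-methoxyphenyl]boronic acid | COc1cc(B(O)O)ccc1OCc1ccccc1 | starting material |
| 7 | methyl (S)-3-[3-(benzyloxy)-6-bromo-2-methoxyphenyl]-3-[4-(benzyloxy)-3-methoxyphenyl]propanoate | COc1cc([C@H](CC(=O)OC)c2c(Br)ccc(OCc3ccccc3)c2OC)ccc1OCc1ccccc1 | intermediate |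
| 8 | tert-butyl bromoacetate | CC(C)(C)OC(=O)CBr | starting material |
| 9 | 4-tert-butyl 1-methyl 2-{(S)-[3-(benzyloxy)-6-bromo-2-methoxyphenyl][4-(benzyloxy)-3-methoxyphenyl]methyl}succinate (C2 epimers) | COc1cc([C@H](C(C(=O)OC)CC(=O)OC(C)(C)C)c2c(Br)ccc(OCc3ccccc3)c2OC)ccc1OCc1ccccc1 | intermediate |
| 10 | 6-formyl analogue of 9 | COc1cc([C@H](C(C(=O)OC)CC(=O)OC(C)(C)C)c2c(C=O)ccc(OCc3ccccc3)c2OC)ccc1OCc1ccccc1 | intermediate |
| 11 | 3-tert-butyl 2-methyl (1S,2R)-7-(benzyloxy)-1-[4-(benzyloxy)-3-methoxyphenyl]-8-methoxy-1,2-dihydronaphthalene-2,3-dicarboxylate | COc1cc([C@H]2c3c(ccc(OCc4ccccc4)c3OC)C=C(C(=O)OC(C)(C)C)[C@@H]2C(=O)OC)ccc1OCc1ccccc1 | intermediate |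
| 12 | [(1S,2R)-7-(benzyloxy)-1-[4-(benzyloxy)-3-methoxyphenyl]-8-methoxy-1,2-dihydronaphthalene-2,3-diyl]dimethanol | COc1cc([C@H]2c3c(ccc(OCc4ccccc4)c3OC)C=C(CO)[C@@H]2CO)ccc1OCc1ccccc1 | intermediate |
| 13 | (1S,2R)-7-(benzyloxy)-1-[4-(benzyloxy)-3-methoxyphenyl]-2-(hydroxymethyl)-8-methoxy-1,2-dihydronaphthalene-3-carbaldehyde | COc1cc([C@H]2c3c(ccc(OCc4ccccc4)c3OC)C=C(C=O)[C@@H]2CO)ccc1OCc1ccccc1 | intermediate |
| 14 | vitedoin A, (1S,2R)-7-hydroxy-1-(4-hydroxy-3-methoxyphenyl)-2-(hydroxymethyl)-8-methoxy-1,2-dihydronaphthalene-3-carbaldehyde | COc1cc([C@H]2c3c(ccc(O)c3OC)C=C(C=O)[C@@H]2CO)ccc1O | target |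

**Step count:** 10 steps in total. The longest linear sequence is 10 steps (1 → 2 → 3 → 5 → 7 → 9 → 10 → 11 → 12 → 13 → 14). Benzylation of the phenol in step 2 and debenzylation in step 10 are the only protecting-group steps.

**Three steps most likely to fail**
1. **Step 4 (Rh asymmetric arylation).** The β-carbon of the cinnamate sits between a 2,6-disubstituted aryl ring and a trisubstituted-like environment, so it is hindered.
   - Fallback: use an Evans chiral-auxiliary route. Make the N-cinnamoyl (R)-4-phenyloxazolidinone from the bromo-aldehyde, add Ar'MgBr with CuBr·SMe2, then cleave the auxiliary and esterify to reach 7.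
2. **Step 7 (aldol condensation with C2 equilibration).** Strong base could also isomerise the C7=C8 double bond into conjugation with both esters, giving a 1,4-dihydro isomer, or leave a cis/trans mixture at C2.
   - Fallback: close the ring by ring-closing metathesis instead. Vinylate the aryl bromide of 9 with potassium vinyltrifluoroborate, α-methylenate the tert-butyl ester, and close with a Hoveyda–Grubbs II catalyst. Then epimerise C2 under mild conditions.
3. **Step 10 (global debenzylation).** BCl3 might chlorinate the primary alcohol or damage the enal.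
   - Fallback: use MOM ethers on both phenols from the start (MOM-protect 2, use the MOM-protected boronic acid) and remove them in the last step with ZnBr2/n-PrSH.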